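**Retrosynthetic overview**

1. The target comes from its heptakis-TIPS ether 27, and 27 from the 2-aryl-4,5-dihydrofuran 26 by OH-directed syn-hydrogenation of C2=C3, so that H-2 and H-3 both arrive on the face of the C4 hydroxyl (the 2,3-cis oxolane).
2. Key disconnection: the oxolane C2–aryl bond, made at the enol ether oxidation level by a one-flask Ir-catalysed C–H borylation/Suzuki–Miyaura coupling of arene 22 (fragment A, no handle at the reacting carbon) with ketene acetal phosphate 23.
3. Enabling feature: in the oxolane-bearing guaiacyl ring (ring C, 1,2,3-trisubstituted by the biaryl bond, O and OMe) the carbon para to the phenolic oxygen carries the only aromatic H with two H-bearing neighbours; every other Ar–H of fragment A is ortho to a substituent. The ring oxygen O1 on C2 lets C2 be a lactone carbonyl, hence an enol phosphate.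
4. Fragment A: tetralin ring by hemiketal reduction/Friedel–Crafts cyclisation after adding a biaryllithium to lactone 12. Lactone 12 comes from (S)-malic acid (quaternary C4 by enolate alkylation) and vanillin, with C3 set by anti-selective hydroxymethylation.
5. Ring order: butyrolactone ring (step 6), then the tetralin ring of fragment A (step 13, one copy of 12 consumed), then a second copy of 12 attached as a dihydrofuran (step 16), then the oxolane (step 17).

Key step: step 16

Remark: the stereodescriptors are read as oxolane (2R,3R,4S), meaning aryl, CH2OH and benzyl mutually cis with the tertiary OH on the other face, and tetralin (1S,2S,3S).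

**Route**

Step 1
Reactants: 1 vanillin
Product: 2 3-methoxy-4-(triisopropylsilyloxy)benzaldehyde
Conditions: TIPSCl, imidazole, DMF, rt
Reagents that add atoms: chlorotriisopropylsilane, CC(C)[Si](Cl)(C(C)C)C(C)C
Why: O-silylation of the phenol (silyl ether formation); the aryl TIPS ether should tolerate the later bases, hydrides, acid and palladium steps and carries no aromatic C–H.

Step 2
Reactants: 2 3-methoxy-4-(triisopropylsilyloxy)benzaldehyde
Product: 3 [3-methoxy-4-(triisopropylsilyloxy)phenyl]methanol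
Conditions: NaBH4, MeOH/THF, 0 °C
Reagents that add atoms: none
Why: Borohydride reduction of the aldehyde to the benzylic alcohol.

Step 3
Reactants: 3 [3-methoxy-4-(triisopropylsilyloxy)phenyl]methanol
Product: 4 4-(bromomethyl)-2-methoxy-1-(triisopropylsilyloxy)benzene
Conditions: PBr3 (0.4 equiv), Et2O, 0 °C; used at once
Reagents that add atoms: phosphorus tribromide, BrP(Br)Br
Why: Alcohol-to-bromide substitution through the dibromophosphite ester, which is fast for an electron-rich benzylic alcohol.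

Step 4
Reactants: 5 (S)-malic acid
Product: 6 2-[(2S,4S)-2-tert-butyl-5-oxo-1,3-dioxolan-4-yl]acetic acid
Conditions: pivalaldehyde, TsOH (cat.), H2SO4 (cat.), pentane, reflux, Dean–Stark
Reagents that add atoms: pivalaldehyde, CC(C)(C)C=O
Why: Acid-catalysed acetalisation of the α-hydroxy acid with azeotropic water removal; the cis dioxolanone should be the thermodynamic, crystalline product, its acetal centre relayed from the malic acid centre.

Step 5
Reactants: 6 2-[(2S,4S)-2-tert-butyl-5-oxo-1,3-dioxolan-4-yl]acetic acid; 4 4-(bromomethyl)-2-methoxy-1-(triisopropylsilyloxy)benzene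
Product: 7 2-[(2S,4S)-2-tert-butyl-4-{[3-methoxy-4-(triisopropylsilyloxy)phenyl]methyl}-5-oxo-1,3-dioxolan-4-yl]acetic acid
Conditions: LiN(SiMe3)2 (2.1 equiv), THF, −78 °C; then 4, −78 to −30 °C; aq. HCl work-up
Reagents that add atoms: none
Why: Alkylation of the dioxolanone lithium enolate with self-regeneration of the stereocentre: the tert-butyl group shields one face, the benzyl bromide enters trans to it, and the quaternary carbinol carbon forms with net retention (S).

Step 6
Reactants: 7 2-[(2S,4S)-2-tert-butyl-4-{[3-methoxy-4-(triisopropylsilyloxy)phenyl]methyl}-5-oxo-1,3-dioxolan-4-yl]acetic acid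
Product: 9 (4S)-4-hydroxy-4-{[3-methoxy-4-(triisopropylsilyloxy)phenyl]methyl}oxolan-2-one, via dihydroxy acid 8 (not isolated)
Conditions: NaBH4 (4 equiv), EtOH/THF, 0 °C to rt; then 2 M HCl, rt
Reagents that add atoms: none
Why: Borohydride reduction of the activated dioxolanone carbonyl to the primary alcohol (pivalaldehyde is released and reduced, the carboxylate is spared), then acid-catalysed γ-lactonisation; the quaternary stereocentre is not involved.

Step 7
Reactants: 9 (4S)-4-hydroxy-4-{[3-methoxy-4-(triisopropylsilyloxy)phenyl]methyl}oxolan-2-one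
Product: 10 (3S,4S)-4-hydroxy-3-(hydroxymethyl)-4-{[3-methoxy-4-(triisopropylsilyloxy)phenyl]methyl}oxolan-2-one
Conditions: LiN(iPr)2 (2.2 equiv), THF, −78 to −40 °C; CH2O (gas), −78 °C
Reagents that add atoms: formaldehyde, C=O
Why: Fráter–Seebach-type hydroxymethylation (aldol with formaldehyde) of the alkoxide–enolate dianion: the electrophile should add anti to the lithium alkoxide, placing CH2OH trans to OH and cis to the benzyl group (3S).

Step 8
Reactants: 10 (3S,4S)-4-hydroxy-3-(hydroxymethyl)-4-{[3-methoxy-4-(triisopropylsilyloxy)phenyl]methyl}oxolan-2-one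
Product: 12 (3S,4S)-4-{[3-methoxy-4-(triisopropylsilyloxy)phenyl]methyl}-3-[(triisopropylsilyloxy)methyl]-4-(trimethylsilyloxy)oxolan-2-one, via primary TIPS ether 11 (not isolated)
Conditions: TIPSCl (1.1 equiv), imidazole, DMF, 0 °C to rt; then TMSCl (1.5 equiv), rt
Reagents that add atoms: chlorotriisopropylsilane, CC(C)[Si](Cl)(C(C)C)C(C)C; chlorotrimethylsilane, C[Si](C)(C)Cl
Why: Sequential silyl ether formation: the bulky chlorosilane takes only the primary hydroxyl, then the small TMS group caps the tertiary hydroxyl as a base-stable ether that can be removed selectively later.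

Step 9
Reactants: 13 4-bromo-2-methoxyphenol
Product: 14 4-bromo-2-iodo-6-methoxyphenol
Conditions: N-iodosuccinimide, TsOH (cat.), MeCN, 0 °C to rt
Reagents that add atoms: N-iodosuccinimide, O=C1CCC(=O)N1I
Why: Electrophilic aromatic iodination; the free phenol directs ortho and its para position is blocked by bromine.

Step 10
Reactants: 14 4-bromo-2-iodo-6-methoxyphenol; 15 (2-hydroxy-3-methoxyphenyl)boronic acid
Product: 16 5-bromo-3,3'-dimethoxybiphenyl-2,2'-diol
Conditions: Pd(PPh3)4 (3 mol %), Na2CO3, DME/H2O, 60 °C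
Reagents that add atoms: none
Why: Suzuki–Miyaura coupling, chemoselective because oxidative addition of zerovalent palladium into C–I is much faster than into C–Br.

Step 11
Reactants: 16 5-bromo-3,3'-dimethoxybiphenyl-2,2'-diol
Product: 17 5-bromo-3,3'-dimethoxy-2,2'-bis(triisopropylsilyloxy)biphenyl
Conditions: TIPSOTf (2.5 equiv), 2,6-lutidine, CH2Cl2, 0 °C to rt
Reagents that add atoms: triisopropylsilyl trifluoromethanesulfonate, CC(C)[Si](OS(=O)(=O)C(F)(F)F)(C(C)C)C(C)C
Why: Silyl ether formation with the silyl triflate, which is reactive enough for the two hindered 2,6-disubstituted phenols.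

Step 12
Reactants: 17 5-bromo-3,3'-dimethoxy-2,2'-bis(triisopropylsilyloxy)biphenyl; 12 silylated lactone
Product: 19 2-biaryl hemiketal of lactone 12 (mixture at C2), via aryllithium 18 (not isolated)
Conditions: n-BuLi (1.05 equiv), THF, −78 °C; then 12, −78 °C
Reagents that add atoms: none
Why: Bromine–lithium exchange and 1,2-addition of the aryllithium to the lactone carbonyl (the lactone-addition stage of a C-aryl glycoside synthesis); the tetrahedral lithium hemiketal should persist at −78 °C and prevent double addition.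

Step 13
Reactants: 19 2-biaryl hemiketal
Product: 21 (1S,2S,3S)-1-biaryl-tetralin diol (free tertiary OH and free C3 CH2OH), via 2-aryloxolane 20 (not isolated)
Conditions: Et3SiH (1.2 equiv), CF3CO2H, CH2Cl2, −20 °C to rt; NaHCO3/MeOH work-up
Reagents that add atoms: none
Why: Ionic hydrogenation of the aryl hemiketal gives oxolane 20, whose benzylic C–O bond ionises in the acid; the p-silyloxybenzyl cation then undergoes a six-membered Friedel–Crafts cyclisation para to the OMe of the benzyl ring (the olivil-to-cycloolivil rearrangement), with the aryl group expected pseudo-equatorial and trans to the C2 CH2OTIPS group (C1 = S), while the acid also cleaves the tertiary TMS ether.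

Step 14
Reactants: 21 tetralin diol
Product: 22 fragment A (penta-TIPS ether, tertiary OH free)
Conditions: TIPSCl, imidazole, DMAP (cat.), DMF, rt
Reagents that add atoms: chlorotriisopropylsilane, CC(C)[Si](Cl)(C(C)C)C(C)C
Why: Selective silylation of the primary alcohol; the hindered tertiary alcohol should remain free and is harmless in the following steps.

Step 15
Reactants: 12 silylated lactone
Product: 23 diphenyl (4S)-4-{[3-methoxy-4-(triisopropylsilyloxy)phenyl]methyl}-3-[(triisopropylsilyloxy)methyl]-4-(trimethylsilyloxy)-4,5-dihydrofuran-2-yl phosphate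
Conditions: KN(SiMe3)2 (1.2 equiv), (PhO)2P(O)Cl (1.3 equiv), HMPA, THF, −78 °C
Reagents that add atoms: diphenyl chlorophosphate, O=P(Cl)(Oc1ccccc1)Oc1ccccc1
Why: Ketene acetal phosphate formation by O-phosphorylation of the potassium lactone enolate at −78 °C, where HMPA favours O- over C-attack and trapping should outrun β-elimination; the C3 stereocentre is erased on purpose.

Step 16
Reactants: 22 fragment A; 23 ketene acetal phosphate
Product: 26 2-aryl-4,5-dihydrofuran with free C4 hydroxyl, via arylboronate 24 (not isolated), via trimethylsilyl ether 25 (not isolated)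
Conditions: [Ir(OMe)(cod)]2 (3 mol %), 4,4'-di-tert-butyl-2,2'-bipyridine (6 mol %), B2pin2 (1.3 equiv), THF, 80 °C; evaporate; then 23, Pd(OAc)2 (5 mol %), SPhos (10 mol %), K3PO4 (3 M aq.), THF, 50 °C; then MeOH, K2CO3 (0.2 equiv), 0 °C
Reagents that add atoms: none
Why: An iridium tris(boryl) complex activates and borylates 22 only at the carbon para to the silyloxy group of ring C to give 24; in the same flask zerovalent palladium inserts into the C2–O(phosphate) bond of 23, transmetalates with 24 and reductively eliminates to forge the oxolane C2–aryl bond as dihydrofuran 25, whose tertiary TMS ether is then methanolysed to 26. The closest known reaction types are the one-pot Ir-catalysed arene borylation/Suzuki–Miyaura sequence and the cross-coupling of lactone-derived ketene acetal phosphates (the logic of 1-aryl glycal synthesis). No ring is closed and no stereocentre is created here; the bond is made with C2 and C3 planar so that step 17 can set both at once. The step needs site selectivity in the C–H activation, and the substitution pattern secures it: the reacting C–H is the only aromatic hydrogen of 22 without an ortho substituent (every Ar–H of the tetralin and of the central ring is flanked by a substituent, and the silyl groups carry no aromatic C–H). Chemoselectivity on palladium is secured because the phosphate-bearing C2 is the only C(sp2)–O electrophile present, and the free tertiary alcohol, the aryl silyl ethers and the enol ether product are expected to be inert to the mildly basic medium.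

Step 17
Reactants: 26 2-aryl-4,5-dihydrofuran with free C4 hydroxyl
Product: 27 heptakis-TIPS ether of the target
Conditions: [Ir(cod)(PCy3)(py)]PF6 (15 mol %), H2 (20 bar), CH2Cl2, rt
Reagents that add atoms: none
Why: Hydroxyl-directed homogeneous hydrogenation with a cationic iridium catalyst: the allylic tertiary C4–OH binds the metal and both hydrogens are delivered syn to it across the tetrasubstituted enol ether, so H-2 and H-3 lie on the OH face and aryl, CH2OTIPS and benzyl end up mutually cis (2R,3R).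

Step 18
Reactants: 27 heptakis-TIPS ether of the target
Product: 28 target CNP0344108.1
Conditions: Bu4NF, AcOH (1:1, 10 equiv), THF, 0 °C to rt
Reagents that add atoms: none
Why: Fluoride cleavage of the seven silyl ethers under acetic acid buffering, which avoids both strong base and the acid that would cyclise the oxolane unit onto its benzyl ring.

**Compound list**

1 | vanillin (4-hydroxy-3-methoxybenzaldehyde) | COc1cc(C=O)ccc1O | starting material
2 | 3-methoxy-4-(triisopropylsilyloxy)benzaldehyde | COc1cc(C=O)ccc1O[Si](C(C)C)(C(C)C)C(C)C | intermediate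
3 | [3-methoxy-4-(triisopropylsilyloxy)phenyl]methanol | COc1cc(CO)ccc1O[Si](C(C)C)(C(C)C)C(C)C | intermediate
4 | 4-(bromomethyl)-2-methoxy-1-(triisopropylsilyloxy)benzene | COc1cc(CBr)ccc1O[Si](C(C)C)(C(C)C)C(C)C | intermediate
5 | (S)-malic acid | OC(=O)C[C@H](O)C(=O)O | starting material
6 | 2-[(2S,4S)-2-tert-butyl-5-oxo-1,3-dioxolan-4-yl]acetic acid (cis) | CC(C)(C)[C@H]1O[C@@H](CC(=O)O)C(=O)O1 | intermediate
7 | 2-[(2S,4S)-2-tert-butyl-4-{[3-methoxy-4-(triisopropylsilyloxy)phenyl]methyl}-5-oxo-1,3-dioxolan-4-yl]acetic acid (benzyl trans to tert-butyl) | CC(C)(C)[C@H]1O[C@@](Cc2ccc(O[Si](C(C)C)(C(C)C)C(C)C)c(OC)c2)(CC(=O)O)C(=O)O1 | intermediate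
8 | (3S)-3-hydroxy-3-(hydroxymethyl)-4-[3-methoxy-4-(triisopropylsilyloxy)phenyl]butanoic acid | COc1cc(C[C@@](O)(CO)CC(=O)O)ccc1O[Si](C(C)C)(C(C)C)C(C)C | intermediate (not isolated)
9 | (4S)-4-hydroxy-4-{[3-methoxy-4-(triisopropylsilyloxy)phenyl]methyl}oxolan-2-one | COc1cc(C[C@@]2(O)COC(=O)C2)ccc1O[Si](C(C)C)(C(C)C)C(C)C | intermediate
10 | (3S,4S)-4-hydroxy-3-(hydroxymethyl)-4-{[3-methoxy-4-(triisopropylsilyloxy)phenyl]methyl}oxolan-2-one (CH2OH trans to OH) | COc1cc(C[C@@]2(O)COC(=O)[C@H]2CO)ccc1O[Si](C(C)C)(C(C)C)C(C)C | intermediate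
11 | (3S,4S)-4-hydroxy-4-{[3-methoxy-4-(triisopropylsilyloxy)phenyl]methyl}-3-[(triisopropylsilyloxy)methyl]oxolan-2-one | COc1cc(C[C@@]2(O)COC(=O)[C@H]2CO[Si](C(C)C)(C(C)C)C(C)C)ccc1O[Si](C(C)C)(C(C)C)C(C)C | intermediate (not isolated)
12 | (3S,4S)-4-{[3-methoxy-4-(triisopropylsilyloxy)phenyl]methyl}-3-[(triisopropylsilyloxy)methyl]-4-(trimethylsilyloxy)oxolan-2-one | COc1cc(C[C@@]2(O[Si](C)(C)C)COC(=O)[C@H]2CO[Si](C(C)C)(C(C)C)C(C)C)ccc1O[Si](C(C)C)(C(C)C)C(C)C | intermediate
13 | 4-bromo-2-methoxyphenol | COc1cc(Br)ccc1O | starting material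
14 | 4-bromo-2-iodo-6-methoxyphenol | COc1cc(Br)cc(I)c1O | intermediate
15 | (2-hydroxy-3-methoxyphenyl)boronic acid | COc1cccc(B(O)O)c1O | starting material
16 | 5-bromo-3,3'-dimethoxybiphenyl-2,2'-diol | COc1cc(Br)cc(-c2cccc(OC)c2O)c1O | intermediate
17 | 5-bromo-3,3'-dimethoxy-2,2'-bis(triisopropylsilyloxy)biphenyl | COc1cc(Br)cc(-c2cccc(OC)c2O[Si](C(C)C)(C(C)C)C(C)C)c1O[Si](C(C)C)(C(C)C)C(C)C | intermediate
18 | [3,3'-dimethoxy-2,2'-bis(triisopropylsilyloxy)biphenyl-5-yl]lithium | [Li]c1cc(OC)c(O[Si](C(C)C)(C(C)C)C(C)C)c(-c2cccc(OC)c2O[Si](C(C)C)(C(C)C)C(C)C)c1 | intermediate (not isolated)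
19 | (3S,4S)-2-[3,3'-dimethoxy-2,2'-bis(triisopropylsilyloxy)biphenyl-5-yl]-4-{[3-methoxy-4-(triisopropylsilyloxy)phenyl]methyl}-3-[(triisopropylsilyloxy)methyl]-4-(trimethylsilyloxy)oxolan-2-ol (mixture at C2) | COc1cc(C[C@@]2(O[Si](C)(C)C)COC(O)(c3cc(OC)c(O[Si](C(C)C)(C(C)C)C(C)C)c(-c4cccc(OC)c4O[Si](C(C)C)(C(C)C)C(C)C)c3)[C@H]2CO[Si](C(C)C)(C(C)C)C(C)C)ccc1O[Si](C(C)C)(C(C)C)C(C)C | intermediate
20 | (2R,3R,4S)-2-[3,3'-dimethoxy-2,2'-bis(triisopropylsilyloxy)biphenyl-5-yl]-4-{[3-methoxy-4-(triisopropylsilyloxy)phenyl]methyl}-3-[(triisopropylsilyloxy)methyl]oxolan-4-ol | COc1cc(C[C@@]2(O)CO[C@@H](c3cc(OC)c(O[Si](C(C)C)(C(C)C)C(C)C)c(-c4cccc(OC)c4O[Si](C(C)C)(C(C)C)C(C)C)c3)[C@H]2CO[Si](C(C)C)(C(C)C)C(C)C)ccc1O[Si](C(C)C)(C(C)C)C(C)C | intermediate (not isolated)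
21 | (1S,2S,3S)-1-[3,3'-dimethoxy-2,2'-bis(triisopropylsilyloxy)biphenyl-5-yl]-3-(hydroxymethyl)-6-methoxy-7-(triisopropylsilyloxy)-2-[(triisopropylsilyloxy)methyl]-1,2,3,4-tetrahydronaphthalen-3-ol (C1 bears the aryl group) | COc1cccc(-c2cc([C@H]3c4cc(O[Si](C(C)C)(C(C)C)C(C)C)c(OC)cc4C[C@@](O)(CO)[C@@H]3CO[Si](C(C)C)(C(C)C)C(C)C)cc(OC)c2O[Si](C(C)C)(C(C)C)C(C)C)c1O[Si](C(C)C)(C(C)C)C(C)C | intermediate
22 | fragment A: the 3-[(triisopropylsilyloxy)methyl] analogue of 21 (penta-TIPS ether, tertiary OH free) | COc1cccc(-c2cc([C@H]3c4cc(O[Si](C(C)C)(C(C)C)C(C)C)c(OC)cc4C[C@@](O)(CO[Si](C(C)C)(C(C)C)C(C)C)[C@@H]3CO[Si](C(C)C)(C(C)C)C(C)C)cc(OC)c2O[Si](C(C)C)(C(C)C)C(C)C)c1O[Si](C(C)C)(C(C)C)C(C)C | intermediate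
23 | diphenyl (4S)-4-{[3-methoxy-4-(triisopropylsilyloxy)phenyl]methyl}-3-[(triisopropylsilyloxy)methyl]-4-(trimethylsilyloxy)-4,5-dihydrofuran-2-yl phosphate | COc1cc(C[C@@]2(O[Si](C)(C)C)COC(OP(=O)(Oc3ccccc3)Oc3ccccc3)=C2CO[Si](C(C)C)(C(C)C)C(C)C)ccc1O[Si](C(C)C)(C(C)C)C(C)C | intermediate
24 | fragment A carrying a pinacolboryl group at biphenyl C5' (para to the 2'-silyloxy group) | COc1cc(B2OC(C)(C)C(C)(C)O2)cc(-c2cc([C@H]3c4cc(O[Si](C(C)C)(C(C)C)C(C)C)c(OC)cc4C[C@@](O)(CO[Si](C(C)C)(C(C)C)C(C)C)[C@@H]3CO[Si](C(C)C)(C(C)C)C(C)C)cc(OC)c2O[Si](C(C)C)(C(C)C)C(C)C)c1O[Si](C(C)C)(C(C)C)C(C)C | intermediate (not isolated)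
25 | (4S)-2-aryl-4,5-dihydrofuran (aryl = fragment A bonded through biphenyl C5') bearing the 4-[3-methoxy-4-(triisopropylsilyloxy)benzyl], 3-[(triisopropylsilyloxy)methyl] and 4-(trimethylsilyloxy) groups | COc1cc(C[C@@]2(O[Si](C)(C)C)COC(c3cc(OC)c(O[Si](C(C)C)(C(C)C)C(C)C)c(-c4cc([C@H]5c6cc(O[Si](C(C)C)(C(C)C)C(C)C)c(OC)cc6C[C@@](O)(CO[Si](C(C)C)(C(C)C)C(C)C)[C@@H]5CO[Si](C(C)C)(C(C)C)C(C)C)cc(OC)c4O[Si](C(C)C)(C(C)C)C(C)C)c3)=C2CO[Si](C(C)C)(C(C)C)C(C)C)ccc1O[Si](C(C)C)(C(C)C)C(C)C | intermediate (not isolated)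
26 | the 4-hydroxy analogue of 25 (TMS removed; two free tertiary alcohols) | COc1cc(C[C@@]2(O)COC(c3cc(OC)c(O[Si](C(C)C)(C(C)C)C(C)C)c(-c4cc([C@H]5c6cc(O[Si](C(C)C)(C(C)C)C(C)C)c(OC)cc6C[C@@](O)(CO[Si](C(C)C)(C(C)C)C(C)C)[C@@H]5CO[Si](C(C)C)(C(C)C)C(C)C)cc(OC)c4O[Si](C(C)C)(C(C)C)C(C)C)c3)=C2CO[Si](C(C)C)(C(C)C)C(C)C)ccc1O[Si](C(C)C)(C(C)C)C(C)C | intermediate
27 | target with its four phenolic and three primary hydroxyls as TIPS ethers; oxolane (2R,3R,4S), tetralin (1S,2S,3S) | COc1cc(C[C@@]2(O)CO[C@@H](c3cc(OC)c(O[Si](C(C)C)(C(C)C)C(C)C)c(-c4cc([C@H]5c6cc(O[Si](C(C)C)(C(C)C)C(C)C)c(OC)cc6C[C@@](O)(CO[Si](C(C)C)(C(C)C)C(C)C)[C@@H]5CO[Si](C(C)C)(C(C)C)C(C)C)cc(OC)c4O[Si](C(C)C)(C(C)C)C(C)C)c3)[C@H]2CO[Si](C(C)C)(C(C)C)C(C)C)ccc1O[Si](C(C)C)(C(C)C)C(C)C | intermediate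
28 | CNP0344108.1: biaryl of a (2R,3R,4S)-2-aryl-4-benzyl-4-hydroxy-3-(hydroxymethyl)oxolane and a (1S,2S,3S)-1-aryl-2,3-bis(hydroxymethyl)tetralin-3,7-diol | COc1cc(C[C@@]2(O)CO[C@@H](c3cc(OC)c(O)c(-c4cc([C@H]5c6cc(O)c(OC)cc6C[C@@](O)(CO)[C@@H]5CO)cc(OC)c4O)c3)[C@H]2CO)ccc1O | target

**Step count and risks**

Total steps: 18. Longest linear sequence: 13 (steps 1, 2, 3, 5, 6, 7, 8, 12, 13, 14, 16, 17, 18).

Step 16. What may go wrong: protodeboronation of the boronate, or hydrolysis of the crowded ketene acetal phosphate while oxidative addition at its tetrasubstituted C2 is slow. The fallback sets out from 22 and lactone 12 and returns at 27. The borylation half is run alone and boronate 24 is isolated. CuBr2 in MeOH/H2O at 80 °C should convert it into the aryl bromide F1. Bromine–lithium exchange (n-BuLi, 2.1 equiv, THF, −78 °C, the first equivalent deprotonating the tertiary alcohol) and addition to 12 should give the hemiketal F2. Et3SiH/BF3·OEt2 in CH2Cl2 at −78 °C should then reduce the aryl oxocarbenium ion by hydride attack on the face of the C4 oxygen, anti to the C3 and benzyl substituents, giving the same 2,3-cis oxolane. K2CO3/MeOH removes the TMS ether to reach 27, so steps 15 and 17 are bypassed.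

Step 15. What may go wrong: β-elimination of a silanolate from the potassium enolate (loss of the C3 side-chain oxygen or the C4 oxygen), or C- instead of O-phosphorylation. The fallback sets out from 12 and re-enters step 16 at 25, which is carried on to 26 as before. iBu2AlH (CH2Cl2, −78 °C) should give the lactol F3. MsCl/Et3N (CH2Cl2, 0 °C to reflux) should dehydrate it to the 4,5-dihydrofuran F4. C2 lithiation with t-BuLi (THF, −78 to 0 °C) and an iodine quench should give the 2-iodo enol ether F5, which replaces 23 in the Suzuki half of step 16 with boronate 24. No enolate with a β-leaving group is formed on this path.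

Step 17. What may go wrong: slow hydrogen uptake at the crowded tetrasubstituted enol ether, acid-type isomerisation by the cationic iridium hydride, or insufficient facial control. The fallback runs from 26 to 27 and makes no new compound (F0). It is a polar two-stage reduction (ionic hydrogenation) with CF3CO2H/Et3SiH in CH2Cl2 at −78 to −40 °C: protonation of the enol ether at C3 on the face opposite the benzyl group, then hydride delivery to the aryl oxocarbenium ion on the hydroxyl face. The reaction is quenched cold, before the benzylic ether can ionise.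

**Further compounds**

F1 | step 16 | fragment A carrying bromine at biphenyl C5' (para to the 2'-silyloxy group) | COc1cc(Br)cc(-c2cc([C@H]3c4cc(O[Si](C(C)C)(C(C)C)C(C)C)c(OC)cc4C[C@@](O)(CO[Si](C(C)C)(C(C)C)C(C)C)[C@@H]3CO[Si](C(C)C)(C(C)C)C(C)C)cc(OC)c2O[Si](C(C)C)(C(C)C)C(C)C)c1O[Si](C(C)C)(C(C)C)C(C)C
F2 | step 16 | hemiketal from lithiated F1 and lactone 12 (mixture at C2) | COc1cc(C[C@@]2(O[Si](C)(C)C)COC(O)(c3cc(OC)c(O[Si](C(C)C)(C(C)C)C(C)C)c(-c4cc([C@H]5c6cc(O[Si](C(C)C)(C(C)C)C(C)C)c(OC)cc6C[C@@](O)(CO[Si](C(C)C)(C(C)C)C(C)C)[C@@H]5CO[Si](C(C)C)(C(C)C)C(C)C)cc(OC)c4O[Si](C(C)C)(C(C)C)C(C)C)c3)[C@H]2CO[Si](C(C)C)(C(C)C)C(C)C)ccc1O[Si](C(C)C)(C(C)C)C(C)C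
F3 | step 15 | (3S,4S)-lactol of 12 (oxolan-2-ol, mixture at C2) | COc1cc(C[C@@]2(O[Si](C)(C)C)COC(O)[C@H]2CO[Si](C(C)C)(C(C)C)C(C)C)ccc1O[Si](C(C)C)(C(C)C)C(C)C
F4 | step 15 | (4S)-4-{[3-methoxy-4-(triisopropylsilyloxy)phenyl]methyl}-3-[(triisopropylsilyloxy)methyl]-4-(trimethylsilyloxy)-4,5-dihydrofuran | COc1cc(C[C@@]2(O[Si](C)(C)C)COC=C2CO[Si](C(C)C)(C(C)C)C(C)C)ccc1O[Si](C(C)C)(C(C)C)C(C)C
F5 | step 15 | 2-iodo derivative of F4 | COc1cc(C[C@@]2(O[Si](C)(C)C)COC(I)=C2CO[Si](C(C)C)(C(C)C)C(C)C)ccc1O[Si](C(C)C)(C(C)C)C(C)C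
F0 | step 17 | none | none
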